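**Retrosynthetic overview**
1. The C4–Br bond of ring A and the C2'–Br and C4'–Br bonds of ring B sit at the natural ortho/para sites of the free OH and of the ether oxygen. They are disconnected first and installed last.
2. C–O disconnection: the diaryl ether goes back to a symmetrical dibromocatechol (Br ortho to each OH) and a phenyl cation equivalent (diaryliodonium salt). Because the two OH groups are equivalent, mono-arylation has only one possible regiochemical outcome.
3. Dearomatisation: the two bromines ortho to oxygen cannot be obtained by brominating catechol. They correspond to the alpha carbons of a cyclohexane-1,2-dione.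
4. Key C–C disconnection: C1–C2 of ring A is the only 1,2-dioxygenated (dissonant) bond in the molecule, and it is cut to an open-chain C6 diester. In the forward direction, two carbonyl carbons that are both natural acceptors are joined after electron transfer inverts their polarity (acyloin coupling).
5. Ring order: ring A is built first (acyloin closure, then aromatisation). Ring B is bought as a benzene ring and attached afterwards.

Numbering used: ring A is the phenol ring (C1 = C–OH, C2 = C–OAr, C3/C4/C6 = C–Br, C5 = C–H). Ring B is the phenoxy ring (primed numbers, C1' on oxygen).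

Assumption: the target SMILES has no stereocentre and no configurationally stable axis, so the compound is achiral, no stereocontrol is needed, and no step creates a stereocentre.

**Step 1**
Reactants: 1 dimethyl adipate (dimethyl hexanedioate)
Product: 2 1,2-bis(trimethylsilyloxy)cyclohex-1-ene
Conditions: Na (4.4 equiv, dispersion), Me3SiCl (4.6 equiv), toluene, reflux, N2; filter; distil
Reagents that add atoms: chlorotrimethylsilane, C[Si](C)(C)Cl
Why: Rühlmann variant of the acyloin condensation: electron transfer from Na turns the two ester carbonyl carbons, normally both electrophilic, into nucleophilic ketyl (acyl-anion-type) centres that couple with each other to close the six-membered ring at C1–C2, and Me3SiCl traps methoxide and the enediolate so that Dieckmann closure cannot compete.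

**Step 2**
Reactants: 2 1,2-bis(trimethylsilyloxy)cyclohex-1-ene
Product: 5 3,6-dibromobenzene-1,2-diol, via cyclohexane-1,2-dione 3 (not isolated), via 3,6,6-tribromo-2-hydroxycyclohex-2-en-1-one 4 (not isolated)
Conditions: Br2 (4.0 equiv, in portions), CH2Cl2, −78 → 23 °C, dark; evaporate; then Li2CO3 (1.5 equiv), DMF, 60 °C, N2; acidic work-up
Reagents that add atoms: bromine, BrBr
Why: Proposed new method: Br2 first oxidises the enediol bis-silyl ether to dione 3 (a known reaction of acyloin silyl ethers), 3 can then brominate only at its two enolisable alpha carbons C3 and C6, each bromination being slower than the one before so that the count can be held at tribromide 4, and Li2CO3 takes out one HBr (vinylogous E1cB through the dienolate) to leave a dienone that tautomerises to the catechol with bromine ortho to both oxygens; the closest known reaction types are the dehydrohalogenative aromatisation of 2,2,6,6-tetrahalocyclohexanones to 2,6-dihalophenols and of 2,2-dibromo-1-tetralones to 2-bromo-1-naphthols.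

**Step 3**
Reactants: 5 3,6-dibromobenzene-1,2-diol; 6 diphenyliodonium trifluoromethanesulfonate
Product: 7 3,6-dibromo-2-phenoxyphenol
Conditions: KOtBu (1.0 equiv), THF, 0 °C, N2; then 6 (1.0 equiv), 40 °C
Reagents that add atoms: none
Why: Metal-free O-arylation of a phenoxide with a diaryliodonium salt (ligand coupling at trivalent iodine, the phenyl group acting as an aryl cation equivalent) leaves every C–Br bond alone, the two OH groups of 5 are equivalent so only one mono-ether can form, and because 5 (internally hydrogen-bonded mono-anion) is more acidic than 7 the single equivalent of base stays on unreacted 5 and holds back a second arylation.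

**Step 4**
Reactants: 7 3,6-dibromo-2-phenoxyphenol
Product: 9 3,4,6-tribromo-2-(2,4-dibromophenoxy)phenol, via 3,4,6-tribromo-2-(4-bromophenoxy)phenol 8 (not isolated)
Conditions: Br2 (3.3 equiv), 1,2-dichloroethane, 0 → 23 °C; then FeBr3 (5 mol %), 50 °C
Reagents that add atoms: bromine, BrBr
Why: Electrophilic aromatic bromination run to its natural limit: the free OH sends bromine to C4, its only open ortho/para site, and the ether oxygen, which conjugates mainly with the unhindered ring B, sends bromine to C4' and then (FeBr3-assisted) to C2', while the next sites, C5 (meta to OH, between two bromines) and C6' (on a ring that already carries two bromines), are several orders of magnitude less reactive.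

**Compound list**
1 | dimethyl adipate | COC(=O)CCCCC(=O)OC | starting material
2 | 1,2-bis(trimethylsilyloxy)cyclohex-1-ene | C[Si](C)(C)OC1=C(O[Si](C)(C)C)CCCC1 | intermediate
3 | cyclohexane-1,2-dione | O=C1CCCCC1=O | intermediate
4 | 3,6,6-tribromo-2-hydroxycyclohex-2-en-1-one (enol form of 3,3,6-tribromocyclohexane-1,2-dione) | O=C1C(O)=C(Br)CCC1(Br)Br | intermediate
5 | 3,6-dibromobenzene-1,2-diol (3,6-dibromocatechol) | Oc1c(Br)ccc(Br)c1O | intermediate
6 | diphenyliodonium trifluoromethanesulfonate | [O-]S(=O)(=O)C(F)(F)F.c1ccc(cc1)[I+]c1ccccc1 | starting material
7 | 3,6-dibromo-2-phenoxyphenol | Oc1c(Br)ccc(Br)c1Oc1ccccc1 | intermediate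
8 | 3,4,6-tribromo-2-(4-bromophenoxy)phenol | Oc1c(Br)cc(Br)c(Br)c1Oc1ccc(Br)cc1 | intermediate
9 | 3,4,6-tribromo-2-(2,4-dibromophenoxy)phenol | Oc1c(Br)cc(Br)c(Br)c1Oc1ccc(Br)cc1Br | target

Total step count: 4. Longest linear sequence: 4 (1 → 2 → 5 → 7 → 9).

**Steps most likely to fail**

Step 2. The bromine count on the ring has to stop at three. In addition, 4 can hand electrophilic bromine to the catechol as it forms, which would give over- and under-brominated material. The fallback sets out from 2 and moves the aromatisation one oxidation level higher, where bromination has a fixed end point. Excess Br2 (6 equiv, CH2Cl2–AcOH, 40 °C) replaces all four alpha hydrogens and gives 3,3,6,6-tetrabromocyclohexane-1,2-dione F1. Et3N (2.1 equiv, Et2O, −20 °C) removes two HBr to give 3,6-dibromocyclohexa-3,5-diene-1,2-dione F2. Aqueous Na2S2O4, added at once, reduces this quinone, and the route is rejoined at 5.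

Step 3. The free catechol may be arylated twice, or it may be oxidised by the iodonium salt. The fallback sets out from 5 and breaks the symmetry by protection. MeI (1.0 equiv) with Li2CO3 in DMF gives 3,6-dibromo-2-methoxyphenol F3. Its single phenoxide is phenylated with 6 (KOtBu, THF, 40 °C) to 1,4-dibromo-2-methoxy-3-phenoxybenzene F4. BBr3 (CH2Cl2, −78 → 0 °C) then cleaves the methyl ether, and the route is rejoined at 7.

Step 4. The last bromination (C2') takes place on a ring of roughly benzene-like reactivity. It may stall at 8, or it may need forcing conditions that erode selectivity. The fallback sets out from 5 and brings ring B in already brominated. 1,3-Dibromobenzene, I2, mCPBA and CF3SO3H (CH2Cl2, 40 °C) give bis(2,4-dibromophenyl)iodonium trifluoromethanesulfonate F5. This arylates 5 (KOtBu, THF, 40 °C) to 3,6-dibromo-2-(2,4-dibromophenoxy)phenol F6. One equivalent of Br2 in AcOH at 23 °C then brominates only para to the OH, and the route is rejoined at 9.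

**Further compounds**
F1 | step 2 | 3,3,6,6-tetrabromocyclohexane-1,2-dione | O=C1C(=O)C(Br)(Br)CCC1(Br)Br
F2 | step 2 | 3,6-dibromocyclohexa-3,5-diene-1,2-dione | O=C1C(=O)C(Br)=CC=C1Br
F3 | step 3 | 3,6-dibromo-2-methoxyphenol | COc1c(O)c(Br)ccc1Br
F4 | step 3 | 1,4-dibromo-2-methoxy-3-phenoxybenzene | COc1c(Br)ccc(Br)c1Oc1ccccc1
F5 | step 4 | bis(2,4-dibromophenyl)iodonium trifluoromethanesulfonate | [O-]S(=O)(=O)C(F)(F)F.Brc1ccc([I+]c2ccc(Br)cc2Br)c(Br)c1
F6 | step 4 | 3,6-dibromo-2-(2,4-dibromophenoxy)phenol | Oc1c(Br)ccc(Br)c1Oc1ccc(Br)cc1Br
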